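Remark on the chemistry: atom labels C1–C15 follow guaiane numbering on every bicyclic compound (ring A = C1–C5, ring B = C1, C5–C10, C14 on C10, C15 on C4, C11 on C7). Commercial (R)-(−)-linalool of high enantiomeric purity is assumed, because the optical purity of the target rests on it.

## Analysis of the target

The target 34 is a guaiane-type hydroazulene: five-membered ring A (C1–C5) is fused to seven-membered ring B (C1, C5–C10) through a tetrasubstituted C1=C10 alkene. It carries methyl groups on C4 and C10, a 2-hydroxypropan-2-yl group (C11) on C7 and an (E)-4-hydroxycinnamate on the C8 oxygen. There are four stereocentres, all S: C4 and C5 on ring A (C4 methyl cis to the C5–C6 bond, so H4 and H5 share a face) and C7 and C8 on ring B (side chain and ester oxygen trans, H7 on the face of H5). C5 is the hub: it is the only ring-fusion stereocentre, it is allylic and cannot be epimerised, and every other centre must be related to it, C4 directly and the C7/C8 pair across C6. The sensitive groups are the tertiary alcohol (elimination), the tetrasubstituted alkene (migration under acid, and it must survive every reduction and hydroboration) and the cinnamate with its free phenol (conjugate addition, acyl transfer), which therefore goes on last. The hard points are the closure of a seven-membered ring, a fully substituted alkene at the fusion, the distinction between C6 and C8 on either side of C7, and the stereochemical relay from C5 to C7/C8. The strategy rests on the C1=C10 alkene with the C5 methine beside it: these are the two alkyne carbons and the alkene terminus of an yne–vinylcyclopropane cycloadduct, whose five-carbon unit supplies C5–C9 and delivers an oxygen on C7.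

## Retrosynthetic reasoning

C8–O acyl bond. 34 is cut at the ester into diol 29 and the silyl-protected acid 32 (from 30), through the protected ester 33. The cinnamate would not survive organometallic addition, hydroboration or hydrogenation, so it must come last. The forward reaction has to acylate the secondary C8 hydroxyl and leave the tertiary C11 hydroxyl alone, which steric demand should ensure.

C8–O and C7–H bonds. 29 is traced to the allylic alcohol 27 with a C7=C8 alkene. Hydroboration–oxidation puts oxygen on the less substituted C8 and hydrogen on C7 in a syn addition, which gives the trans relationship directly. What remains to be earned is the face, which must be the face of H5.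

C7–C11 bond and the two C11 methyls. 27 is cut to the unsaturated ester 25 (twofold methyl addition), 25 to the enol triflate 24 (carbonylation) and 24 to the C7 ketone 22. Cutting here uses a ring ketone at C7 as the single handle for both the side chain and the C8 oxygen. The price is that 22 must be enolised toward C8 and not toward C6.

C4–H bond. 22 is traced to the diene 21 (hydrogenation from the face opposite the C5–C6 bond) and 21 to the tertiary alcohol 20 (dehydration), which comes from the cycloadduct 19 by loss of both silyl groups. C4 is a temporary stereocentre: it arrives oxygenated from the chiral pool, steers C5 and is then rebuilt as the C4 methine. The reset is placed immediately after the cycloaddition, because later the molecule would hold two tertiary alcohols (C4 and C11) that cannot be dehydrated selectively without a protecting-group detour. At this stage only the tetrasubstituted alkene competes in the hydrogenation. In 20 the C4 oxygen is cis to H5, so the elimination must be an anti (E2) process; a syn elimination would remove H5 and destroy the centre made in the key step.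

C1–C5 and C9–C10 bonds. 19 is opened to the acyclic yne–vinylcyclopropane 18. This one cut removes both rings, the tetrasubstituted alkene and the C5 stereocentre, and leaves a chain with one stereocentre. The forward cycloaddition must control C5 from C4 and place the enol ether at C6=C7.

C6–C7 bond and the silyl ether. 18 comes from cyclopropanol 17, which is cut between the alkene and the cyclopropane into the E-iodoalkene 10 (as its metal derivative 14) and cyclopropanone 16, released in the flask from hemiacetal 12, itself made from 11. This joins the two halves late and uses the cyclopropane as a bought three-carbon unit.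

The chiral chain. 10 is traced to aldehyde 9 (one-carbon iodo-olefination), 9 to enyne 7 (cleavage of the vinyl group), 7 to dibromoalkene 5 and aldehyde 4 (alkyne construction and C-methylation), and 4 to the silyl ether 2 of (R)-linalool 1 (cleavage of the trisubstituted alkene). The carbinol carbon of 1 becomes C4 with its methyl and oxygen, so no stereocentre has to be made before the key step.

## Alternatives that were turned down

Alternative 1: The C1=C10 alkene itself is disconnected. C1 and C10 would be the two α-carbons of an eight-membered cyclic sulfone A2, and a Ramberg–Bäcklund reaction (α-halogenation by a hydroxide base with a tetrahalomethane, closure to the episulfone, sulfur extrusion) would contract the ring to ring B and give the acetonide A1 of diol 29. In its favour, all four stereocentres would be in place before the alkene exists, so nothing would be erased and no reduction or hydroboration would have to spare the alkene; on stereochemical security it is stronger than the chosen route. Against it, A2 needs a medium-ring closure onto a fully elaborated ring A piece with a C7/C8-bearing chain, which is a long linear sequence with its own relay problem. Both α-carbons are tertiary C–H centres, the least favourable case for halogenation and for closure to a tetrasubstituted alkene. The carbene released by the halogenating medium would also add to the electron-rich product alkene. The chosen route offers in exchange a single catalytic step that makes both rings and the alkene from an acyclic precursor reached in nine steps.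

Alternative 2: Ring B is cut at C8–C9 and C5–C6. A silyl triflate would ionise the acetal A5 to an alkoxy-substituted oxyallyl cation, which would add across the termini of the 1-isopropenylcyclopentene A4 in a [4+3] cycloaddition to give ketone A3, with C7 as carbonyl, a benzyloxy group on C8 and C1=C10 in place. Its strong point is that the C8 oxygen and the C7 carbonyl arrive together. The chosen route has to earn that by a regioselective enolisation and a hydroboration, so on this point the alternative is better. Against it, A4 carries a tertiary allylic silyl ether at C4 that the same Lewis acid can ionise. The semicyclic diene must reach the s-cis form and is prone to cationic oligomerisation. An unsymmetrical cation meets an unsymmetrical diene, so two regiochemistries and a stepwise path are open. Three selectivities (the C5 face, C8 relative to C5, regiochemistry) would be needed in one intermolecular event. Ring A with its C4 centre would still have to be made separately, so no steps are saved. The chosen key step is intramolecular, runs under neutral conditions and sets one stereocentre only.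

Alternative 3: The C5–C1 and C5–C6 bonds are cut. An aryl diazoketone A7 would give a carbenoid at C5 under a divalent rhodium tetracarboxylate dimer, Rh2(O2CR)4. Intramolecular Buchner addition to the arene C1–C6 bond and electrocyclic opening of the cyclopropane-fused valence isomer would give the trienone A6, with ring A closed and ring B expanded from the arene. In its favour, the arene fixes the positions of the C7 side chain, the C8 oxygen and the C10 methyl, so the C6/C8 regiochemistry question does not arise. Chiral catalysts of this class could set C5, the only stereocentre, by catalyst control. On both points it is at least as strong as the chosen route. Against it, A6 sits at the wrong oxidation level: the C6=C7 and C8=C9 alkenes must be reduced with creation of C7 and C8 while C1=C10 is kept, in a conjugated triene. C5 is α to the C4 ketone and doubly allylic, so the centre just made is prone to enolisation and double-bond migration. The carbenoid can also attack the other ortho bond or insert into an aromatic C–H bond of the electron-rich ring. The C4 methyl would still need olefination and a face-selective hydrogenation. The chosen route gives a cycloadduct at the right oxidation level whose C5 centre cannot epimerise.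

Key step: step 10

## Route

Step 1
Reactants: 1 (R)-linalool
Product: 2 (R)-triethyl[(3,7-dimethylocta-1,6-dien-3-yl)oxy]silane
Conditions: Et3SiOTf, 2,6-lutidine, CH2Cl2, −78 to 0 °C
Reagents that add atoms: triethylsilyl trifluoromethanesulfonate, CC[Si](CC)(CC)OS(=O)(=O)C(F)(F)F
Why: Silylation of a tertiary alcohol with a silyl triflate and a hindered pyridine; the stereocentre is not touched. The triethylsilyl group is the bulky partner of the methyl group on C4 for step 10 and still leaves with fluoride in step 11.

Step 2
Reactants: 2 (R)-triethyl[(3,7-dimethylocta-1,6-dien-3-yl)oxy]silane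
Product: 4 (R)-4-methyl-4-(triethylsilyloxy)hex-5-enal, via secondary ozonide 3 (not isolated)
Conditions: O3 (about 1 equiv, Sudan Red 7B end point), CH2Cl2, −78 °C; then Me2S, −78 °C to rt
Reagents that add atoms: ozone, [O-][O+]=O
Why: Ozonolysis with reductive work-up. Ozone should take the electron-rich trisubstituted alkene well ahead of the vinyl group, which is monosubstituted, sits on a fully substituted carbon and is deactivated by the allylic oxygen.

Step 3
Reactants: 4 (R)-4-methyl-4-(triethylsilyloxy)hex-5-enal
Product: 5 (R)-[(7,7-dibromo-3-methylhepta-1,6-dien-3-yl)oxy]triethylsilane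
Conditions: CBr4, PPh3, Zn, CH2Cl2, 0 °C to rt
Reagents that add atoms: carbon tetrabromide, BrC(Br)(Br)Br
Why: First stage of the Corey–Fuchs reaction, a Wittig-type dibromomethylenation of the aldehyde. Zinc keeps the medium free of acidic phosphorus bromides, so the silyl ether and the vinyl group should survive.

Step 4
Reactants: 5 (R)-[(7,7-dibromo-3-methylhepta-1,6-dien-3-yl)oxy]triethylsilane
Product: 7 (R)-triethyl[(3-methyloct-1-en-6-yn-3-yl)oxy]silane, via lithium acetylide 6 (not isolated)
Conditions: n-BuLi (2.2 equiv), THF, −78 °C; then MeI, −78 °C to rt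
Reagents that add atoms: iodomethane, CI
Why: Second stage of the Corey–Fuchs reaction: bromine–lithium exchange and rearrangement give the lithium acetylide, which is C-methylated in the same flask. The methyl cap also removes the acidic alkyne hydrogen before the organolithium chemistry of step 8.

Step 5
Reactants: 7 (R)-triethyl[(3-methyloct-1-en-6-yn-3-yl)oxy]silane
Product: 9 (R)-2-methyl-2-(triethylsilyloxy)hept-5-ynal, via secondary ozonide 8 (not isolated)
Conditions: O3 (Sudan Red 7B end point), CH2Cl2, −78 °C; then Me2S, −78 °C to rt
Reagents that add atoms: ozone, [O-][O+]=O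
Why: Ozonolysis; alkenes react with ozone far faster than internal alkynes, so titration to the indicator end point should cleave only the vinyl group. The α-silyloxy aldehyde has no α-hydrogen and cannot epimerise.

Step 6
Reactants: 9 (R)-2-methyl-2-(triethylsilyloxy)hept-5-ynal
Product: 10 (R,E)-triethyl[(1-iodo-3-methyloct-1-en-6-yn-3-yl)oxy]silane
Conditions: CrCl2 (6 equiv), CHI3 (2 equiv), THF, 0 °C to rt
Reagents that add atoms: iodoform, IC(I)I
Why: Takai olefination: the geminal dichromium reagent formed from iodoform and divalent chromium adds to the aldehyde and eliminates to the E-iodoalkene. E selectivity is highest with α-branched aldehydes, and the alkyne and silyl ether are inert to the reagent.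

Step 7
Reactants: 11 1-ethoxy-1-(trimethylsiloxy)cyclopropane
Product: 12 1-ethoxycyclopropan-1-ol
Conditions: MeOH, rt
Reagents that add atoms: none
Why: Methanolysis of the labile O–SiMe3 bond gives the cyclopropanone ethyl hemiacetal, the storable form of cyclopropanone.

Step 8
Reactants: 10 (R,E)-triethyl[(1-iodo-3-methyloct-1-en-6-yn-3-yl)oxy]silane; 12 1-ethoxycyclopropan-1-ol
Product: 17 1-[(1E,3R)-3-methyl-3-(triethylsilyloxy)oct-1-en-6-yn-1-yl]cyclopropan-1-ol, via alkenyllithium 13 (not isolated), via alkenylmagnesium bromide 14 (not isolated), via bromomagnesium 1-ethoxycyclopropan-1-olate 15 (not isolated), via cyclopropanone 16 (not isolated)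
Conditions: 10, t-BuLi (2.1 equiv), Et2O, −78 °C, then MgBr2·OEt2; 12, MeMgBr (1.0 equiv), THF, 0 °C; combine, 0 to 40 °C; aq. NH4Cl
Reagents that add atoms: none
Why: Iodine–lithium exchange keeps the E geometry, which also holds the silyl group out of reach of the carbanion. The magnesium hemiacetalate sheds ethoxide to the strained ketone in the flask, where the alkenylmagnesium reagent traps it; this is the known addition of organomagnesium reagents to cyclopropanone hemiacetal. The cyclopropanol is silylated without delay because it is prone to ring opening.

Step 9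
Reactants: 17 1-[(1E,3R)-3-methyl-3-(triethylsilyloxy)oct-1-en-6-yn-1-yl]cyclopropan-1-ol
Product: 18 tert-butyldimethyl({1-[(1E,3R)-3-methyl-3-(triethylsilyloxy)oct-1-en-6-yn-1-yl]cyclopropyl}oxy)silane
Conditions: t-BuMe2SiCl, imidazole, DMF, rt
Reagents that add atoms: tert-butylchlorodimethylsilane, CC(C)(C)[Si](C)(C)Cl
Why: Silylation of the cyclopropanol under non-acidic conditions, which avoids ring expansion or ring opening of the vinylcyclopropanol. The siloxy group is the donor that activates the cyclopropane in step 10.

Step 10
Reactants: 18 tert-butyldimethyl({1-[(1E,3R)-3-methyl-3-(triethylsilyloxy)oct-1-en-6-yn-1-yl]cyclopropyl}oxy)silane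
Product: 19 tert-butyl{[(3R,3aR)-3,8-dimethyl-3-(triethylsilyloxy)-1,2,3,3a,6,7-hexahydroazulen-5-yl]oxy}dimethylsilane
Conditions: [Rh(CO)2Cl]2 (5 mol %), 1,2-dichloroethane (0.02 M), 70 °C
Reagents that add atoms: none
Why: The closest known reaction type is the rhodium-catalysed intramolecular [5+2] cycloaddition of alkyne-tethered vinylcyclopropanes, in which an oxygen substituent on the cyclopropane carbon next to the alkene eases ring opening. Monovalent rhodium binds the vinylcyclopropane and inserts into the C7–C9 bond to give a σ,π-allyl rhodacyclohexene of trivalent rhodium; the tethered alkyne then inserts into the Rh–C5 bond (C1–C5 formed) to give an eight-membered rhodacycle, and C(sp3)–C(sp2) reductive elimination joins C9 to C10 and returns monovalent rhodium. Ring A closes in the insertion through the three-atom tether C2–C3–C4 in a 5-exo-dig sense (C1 bonds to C5, C10 stays outside ring A), and ring B closes in the reductive elimination by contraction of the eight-membered metallacycle to the seven-membered carbocycle. The only new stereocentre, C5, is set in the insertion under control of the quaternary C4 centre: one C4 substituent must point to the side of ring A on which the rhodacycle arm C6–C7(OSi) lies, and the triethylsilyloxy group, with the larger swept volume, should avoid that side, so that C6 comes anti to the C4 oxygen and syn to the C4 methyl (4R,5R). The step needs this facial selectivity, because C4 is erased later and a C5 epimer would then belong to the enantiomeric series; any minor diastereomer is therefore to be removed at 19 or 20. It also needs the cycloaddition to outrun vinylcyclopropane-to-cyclopentene rearrangement and alkyne oligomerisation, which the intramolecular tether, dilution and the donor siloxy group on the cyclopropane should secure. Both alkyne carbons end up in the ring-fusion alkene, so no olefin geometry is at stake, and the mechanism fixes the enol ether at C6=C7, which marks C7 as the ketone carbon.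

Step 11
Reactants: 19 tert-butyl{[(3R,3aR)-3,8-dimethyl-3-(triethylsilyloxy)-1,2,3,3a,6,7-hexahydroazulen-5-yl]oxy}dimethylsilane
Product: 20 (3R,3aR)-3-hydroxy-3,8-dimethyl-2,3,3a,4,6,7-hexahydroazulen-5(1H)-one
Conditions: Bu4NF (3 equiv), THF, 0 °C to rt; aq. NH4Cl
Reagents that add atoms: none
Why: Fluoride cleaves the enol silyl ether (protonation at C6 gives the C7 ketone) and the tertiary triethylsilyl ether in one operation. C5 is β to the ketone and cannot epimerise, and the crystalline-type keto alcohol is the convenient point to remove any C5 epimer.

Step 12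
Reactants: 20 (3R,3aR)-3-hydroxy-3,8-dimethyl-2,3,3a,4,6,7-hexahydroazulen-5(1H)-one
Product: 21 (3aS)-3,8-dimethyl-3a,4,6,7-tetrahydroazulen-5(1H)-one
Conditions: SOCl2, pyridine, CH2Cl2, −40 to 0 °C
Reagents that add atoms: none
Why: Dehydration through the chlorosulfite by base-induced anti elimination (E2). The C4 oxygen is cis to H5, so H5 cannot become antiperiplanar and the C5 centre is spared, while an anti hydrogen on C3 gives the C3=C4 ring alkene. Loss of a methyl hydrogen instead would be harmless, because step 13 saturates either alkene position to the same product.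

Step 13
Reactants: 21 (3aS)-3,8-dimethyl-3a,4,6,7-tetrahydroazulen-5(1H)-one
Product: 22 (3S,3aS)-3,8-dimethyl-2,3,3a,4,6,7-hexahydroazulen-5(1H)-one
Conditions: H2 (1 atm), Rh/Al2O3 (5%), EtOAc, rt
Reagents that add atoms: none
Why: Heterogeneous hydrogenation of the trisubstituted cyclopentene; the tetrasubstituted ring-fusion alkene is too hindered to adsorb, and rhodium on alumina has a low tendency to shift double bonds. Hydrogen is delivered to the face of ring A opposite the C5–C6 bond, so H4 comes cis to H5 and the methyl cis to C6 (4S).

Step 14
Reactants: 22 (3S,3aS)-3,8-dimethyl-2,3,3a,4,6,7-hexahydroazulen-5(1H)-one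
Product: 24 (3S,3aS)-3,8-dimethyl-1,2,3,3a,4,7-hexahydroazulen-5-yl trifluoromethanesulfonate, via potassium enolate 23 (not isolated)
Conditions: KN(SiMe3)2 (1.1 equiv), THF, −78 °C; then PhNTf2, −78 to 0 °C
Reagents that add atoms: N-phenylbis(trifluoromethanesulfonimide), O=S(=O)(N(c1ccccc1)S(=O)(=O)C(F)(F)F)C(F)(F)F
Why: Kinetic enolisation with a hindered amide base, then O-sulfonylation. C6 is flanked by the ring-fusion methine C5 and the cis C4 methyl, whereas C8 has only a methylene neighbour, so deprotonation should go toward C8.

Step 15
Reactants: 24 (3S,3aS)-3,8-dimethyl-1,2,3,3a,4,7-hexahydroazulen-5-yl trifluoromethanesulfonate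
Product: 25 methyl (3S,3aS)-3,8-dimethyl-1,2,3,3a,4,7-hexahydroazulene-5-carboxylate
Conditions: Pd(OAc)2 (5 mol %), PPh3 (10 mol %), CO (1 atm), MeOH, Et3N, DMF, rt to 50 °C
Reagents that add atoms: carbon monoxide, [C-]#[O+]; methanol, CO
Why: Palladium-catalysed methoxycarbonylation of an alkenyl triflate: oxidative addition to zerovalent palladium formed in the flask, CO insertion and methanolysis. The alkene stays at C7=C8.

Step 16
Reactants: 25 methyl (3S,3aS)-3,8-dimethyl-1,2,3,3a,4,7-hexahydroazulene-5-carboxylate
Product: 27 2-[(3S,3aS)-3,8-dimethyl-1,2,3,3a,4,7-hexahydroazulen-5-yl]propan-2-ol, via methyl ketone 26 (not isolated)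
Conditions: MeLi (4 equiv), anhydrous CeCl3 (4 equiv), THF, −78 to 0 °C; aq. NH4Cl
Reagents that add atoms: methyllithium, [Li]C
Why: Twofold 1,2-addition of a methyl organometallic to the ester through the methyl ketone. The organocerium reagent is nucleophilic but weakly basic, which should suppress deprotonation at the doubly allylic C9 and enolisation of the intermediate ketone.

Step 17
Reactants: 27 2-[(3S,3aS)-3,8-dimethyl-1,2,3,3a,4,7-hexahydroazulen-5-yl]propan-2-ol
Product: 29 (3S,3aS,5S,6S)-5-(2-hydroxypropan-2-yl)-3,8-dimethyl-1,2,3,3a,4,5,6,7-octahydroazulen-6-ol, via cyclic alkoxyborane 28 (not isolated)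
Conditions: BH3·THF (2.5 equiv), THF, 0 °C to rt; then NaOH, H2O2, 0 °C to rt
Reagents that add atoms: hydrogen peroxide, OO
Why: Hydroboration–oxidation: boron goes to the less substituted C8 and hydrogen to C7 in a syn addition, and oxidation with retention gives the side chain and the C8 hydroxyl trans. Attack should come from the convex face of ring B, the face of H5 and away from the C4 methyl that lies beneath C6, which sets C7 and C8 relative to C5. The tetrasubstituted C1=C10 alkene reacts much more slowly, and the borane is kept to the amount needed.

Step 18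
Reactants: 30 4-hydroxycinnamic acid
Product: 32 (E)-3-[4-(tert-butyldimethylsilyloxy)phenyl]prop-2-enoic acid, via silyl ester 31 (not isolated)
Conditions: t-BuMe2SiCl (2.2 equiv), imidazole, DMF, rt; then AcOH/THF/H2O, rt
Reagents that add atoms: tert-butylchlorodimethylsilane, CC(C)(C)[Si](C)(C)Cl
Why: Silylation of phenol and acid, then selective hydrolysis of the much more labile silyl ester. The phenol must be masked so that the acid cannot acylate itself in step 19.

Step 19
Reactants: 29 (3S,3aS,5S,6S)-5-(2-hydroxypropan-2-yl)-3,8-dimethyl-1,2,3,3a,4,5,6,7-octahydroazulen-6-ol; 32 (E)-3-[4-(tert-butyldimethylsilyloxy)phenyl]prop-2-enoic acid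
Product: 33 (3S,3aS,5S,6S)-5-(2-hydroxypropan-2-yl)-3,8-dimethyl-1,2,3,3a,4,5,6,7-octahydroazulen-6-yl (E)-3-[4-(tert-butyldimethylsilyloxy)phenyl]prop-2-enoate
Conditions: EDC·HCl, DMAP, CH2Cl2, 0 °C to rt
Reagents that add atoms: none
Why: Steglich esterification; the secondary C8 hydroxyl is acylated and the tertiary C11 hydroxyl is too hindered to react. Acylation occurs on oxygen, so C8 keeps its configuration.

Step 20
Reactants: 33 (3S,3aS,5S,6S)-5-(2-hydroxypropan-2-yl)-3,8-dimethyl-1,2,3,3a,4,5,6,7-octahydroazulen-6-yl (E)-3-[4-(tert-butyldimethylsilyloxy)phenyl]prop-2-enoate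
Product: 34 (3S,3aS,5S,6S)-5-(2-hydroxypropan-2-yl)-3,8-dimethyl-1,2,3,3a,4,5,6,7-octahydroazulen-6-yl (E)-3-(4-hydroxyphenyl)prop-2-enoate
Conditions: Bu4NF, AcOH (1:1), THF, 0 °C
Reagents that add atoms: none
Why: Buffered fluoride cleaves the aryl silyl ether; with acetic acid present no free phenoxide or alkoxide builds up, so acyl transfer to the C11 hydroxyl and isomerisation of the cinnamate should not occur.

## Compound list

1 | (R)-linalool | C=C[C@](C)(O)CCC=C(C)C | starting material
2 | (R)-triethyl[(3,7-dimethylocta-1,6-dien-3-yl)oxy]silane | CC(C)=CCC[C@@](C)(O[Si](CC)(CC)CC)C=C | intermediate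
3 | secondary ozonide of 2: 3,3-dimethyl-5-[(3R)-3-methyl-3-(triethylsilyloxy)pent-4-en-1-yl]-1,2,4-trioxolane | CC1(C)OOC(CC[C@@](C)(O[Si](CC)(CC)CC)C=C)O1 | intermediate
4 | (R)-4-methyl-4-(triethylsilyloxy)hex-5-enal | O=CCC[C@@](C)(O[Si](CC)(CC)CC)C=C | intermediate
5 | (R)-[(7,7-dibromo-3-methylhepta-1,6-dien-3-yl)oxy]triethylsilane | BrC(Br)=CCC[C@@](C)(O[Si](CC)(CC)CC)C=C | intermediate
6 | lithium acetylide: (R)-[6-methyl-6-(triethylsilyloxy)oct-7-en-1-yn-1-yl]lithium | [Li]C#CCC[C@@](C)(O[Si](CC)(CC)CC)C=C | intermediate
7 | (R)-triethyl[(3-methyloct-1-en-6-yn-3-yl)oxy]silane | CC#CCC[C@@](C)(O[Si](CC)(CC)CC)C=C | intermediate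
8 | secondary ozonide of 7: 3-[(2R)-2-(triethylsilyloxy)hept-5-yn-2-yl]-1,2,4-trioxolane | CC#CCC[C@@](C)(O[Si](CC)(CC)CC)C1OCOO1 | intermediate
9 | (R)-2-methyl-2-(triethylsilyloxy)hept-5-ynal | CC#CCC[C@@](C)(O[Si](CC)(CC)CC)C=O | intermediate
10 | (R,E)-triethyl[(1-iodo-3-methyloct-1-en-6-yn-3-yl)oxy]silane | CC#CCC[C@@](C)(O[Si](CC)(CC)CC)/C=C/I | intermediate
11 | 1-ethoxy-1-(trimethylsiloxy)cyclopropane | CCOC1(O[Si](C)(C)C)CC1 | starting material
12 | 1-ethoxycyclopropan-1-ol | CCOC1(O)CC1 | intermediate
13 | alkenyllithium: [(1E,3R)-3-methyl-3-(triethylsilyloxy)oct-1-en-6-yn-1-yl]lithium | CC#CCC[C@@](C)(O[Si](CC)(CC)CC)/C=C/[Li] | intermediate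
14 | alkenylmagnesium bromide: bromo[(1E,3R)-3-methyl-3-(triethylsilyloxy)oct-1-en-6-yn-1-yl]magnesium | CC#CCC[C@@](C)(O[Si](CC)(CC)CC)/C=C/[Mg]Br | intermediate
15 | bromomagnesium 1-ethoxycyclopropan-1-olate | CCOC1(O[Mg]Br)CC1 | intermediate
16 | cyclopropanone | O=C1CC1 | intermediate
17 | 1-[(1E,3R)-3-methyl-3-(triethylsilyloxy)oct-1-en-6-yn-1-yl]cyclopropan-1-ol | CC#CCC[C@@](C)(O[Si](CC)(CC)CC)/C=C/C1(O)CC1 | intermediate
18 | tert-butyldimethyl({1-[(1E,3R)-3-methyl-3-(triethylsilyloxy)oct-1-en-6-yn-1-yl]cyclopropyl}oxy)silane | CC#CCC[C@@](C)(O[Si](CC)(CC)CC)/C=C/C1(O[Si](C)(C)C(C)(C)C)CC1 | intermediate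
19 | tert-butyl{[(3R,3aR)-3,8-dimethyl-3-(triethylsilyloxy)-1,2,3,3a,6,7-hexahydroazulen-5-yl]oxy}dimethylsilane (guaiane numbering: 4-silyloxy-1(10),6-diene, 7-silyl enol ether) | CC1=C2CC[C@@](C)(O[Si](CC)(CC)CC)[C@@H]2C=C(O[Si](C)(C)C(C)(C)C)CC1 | intermediate
20 | (3R,3aR)-3-hydroxy-3,8-dimethyl-2,3,3a,4,6,7-hexahydroazulen-5(1H)-one | CC1=C2CC[C@@](C)(O)[C@@H]2CC(=O)CC1 | intermediate
21 | (3aS)-3,8-dimethyl-3a,4,6,7-tetrahydroazulen-5(1H)-one | CC1=C2CC=C(C)[C@@H]2CC(=O)CC1 | intermediate
22 | (3S,3aS)-3,8-dimethyl-2,3,3a,4,6,7-hexahydroazulen-5(1H)-one | CC1=C2CC[C@H](C)[C@@H]2CC(=O)CC1 | intermediate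
23 | potassium enolate of 22 (C7=C8) | CC1=C2CC[C@H](C)[C@@H]2CC([O-])=CC1.[K+] | intermediate
24 | (3S,3aS)-3,8-dimethyl-1,2,3,3a,4,7-hexahydroazulen-5-yl trifluoromethanesulfonate | CC1=C2CC[C@H](C)[C@@H]2CC(OS(=O)(=O)C(F)(F)F)=CC1 | intermediate
25 | methyl (3S,3aS)-3,8-dimethyl-1,2,3,3a,4,7-hexahydroazulene-5-carboxylate | CC1=C2CC[C@H](C)[C@@H]2CC(C(=O)OC)=CC1 | intermediate
26 | methyl ketone: 1-[(3S,3aS)-3,8-dimethyl-1,2,3,3a,4,7-hexahydroazulen-5-yl]ethan-1-one | CC1=C2CC[C@H](C)[C@@H]2CC(C(C)=O)=CC1 | intermediate
27 | 2-[(3S,3aS)-3,8-dimethyl-1,2,3,3a,4,7-hexahydroazulen-5-yl]propan-2-ol | CC1=C2CC[C@H](C)[C@@H]2CC(C(C)(C)O)=CC1 | intermediate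
28 | cyclic alkoxyborane (1,2-oxaborolane bridging C8 and the C11 oxygen) | CC1=C2CC[C@H](C)[C@@H]2C[C@H](C(C)(C)O3)[C@@H](B3)C1 | intermediate
29 | (3S,3aS,5S,6S)-5-(2-hydroxypropan-2-yl)-3,8-dimethyl-1,2,3,3a,4,5,6,7-octahydroazulen-6-ol | CC1=C2CC[C@H](C)[C@@H]2C[C@H](C(C)(C)O)[C@@H](O)C1 | intermediate
30 | 4-hydroxycinnamic acid | OC(=O)/C=C/c1ccc(O)cc1 | starting material
31 | silyl ester: tert-butyldimethylsilyl (E)-3-[4-(tert-butyldimethylsilyloxy)phenyl]prop-2-enoate | CC(C)(C)[Si](C)(C)OC(=O)/C=C/c1ccc(O[Si](C)(C)C(C)(C)C)cc1 | intermediate
32 | (E)-3-[4-(tert-butyldimethylsilyloxy)phenyl]prop-2-enoic acid | OC(=O)/C=C/c1ccc(O[Si](C)(C)C(C)(C)C)cc1 | intermediate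
33 | (3S,3aS,5S,6S)-5-(2-hydroxypropan-2-yl)-3,8-dimethyl-1,2,3,3a,4,5,6,7-octahydroazulen-6-yl (E)-3-[4-(tert-butyldimethylsilyloxy)phenyl]prop-2-enoate | CC1=C2CC[C@H](C)[C@@H]2C[C@H](C(C)(C)O)[C@@H](OC(=O)/C=C/c2ccc(O[Si](C)(C)C(C)(C)C)cc2)C1 | intermediate
34 | (3S,3aS,5S,6S)-5-(2-hydroxypropan-2-yl)-3,8-dimethyl-1,2,3,3a,4,5,6,7-octahydroazulen-6-yl (E)-3-(4-hydroxyphenyl)prop-2-enoate (CNP0403230.1) | CC1=C2CC[C@H](C)[C@@H]2C[C@H](C(C)(C)O)[C@@H](OC(=O)/C=C/c2ccc(O)cc2)C1 | target

## Step count and least certain steps

Total step count: 20 (steps 7 and 18 are side branches). Longest linear sequence: 18 steps from 1 (steps 1–6, 8–17, 19, 20).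

Step 10 (key step). The most likely failure is insufficient or reversed facial discrimination by the C4 centre. Methyl and silyloxy differ less in near-field size than in overall bulk, and once C4 is erased a C5 epimer counts as the wrong enantiomer, so poor selectivity would cost enantiomeric purity unless the epimers are separated at 19 or 20. A second risk is competing vinylcyclopropane rearrangement when the alkyne insertion is slowed by the neighbouring quaternary centre. The fallback moves the stereocontrol from the substrate to the catalyst. It sets out from 18 and comes back at 19. The cycloaddition would be run with a cationic monovalent rhodium complex of a chiral ligand, for example [Rh(cod)2]SbF6 with the matched enantiomer of BINAP, or [Rh(C2H4)2Cl]2 with a chiral phosphoramidite and NaBArF, so that the catalyst pocket and not the C4 substituents decides the C5 face. This fallback makes no new compound (F0).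

Step 12. The most likely failure is ionisation of the tertiary chlorosulfite (an E1 leak): the C4 cation would lose the allylic H5 and the C5 stereocentre would be destroyed. Double-bond migration toward the same conjugated position during step 13 is the related risk. The fallback avoids both cation and alkene. It sets out from 20 and comes back at 22. Compound 20 would be acylated with methyl chlorooxoacetate (DMAP, pyridine, CH2Cl2) to the tertiary methyl oxalate F1. Bu3SnH with AIBN in toluene at 110 °C would then fragment the oxalate to the C4 radical, which takes a hydrogen atom from the stannane on the face opposite the C5–C6 bond and gives 22 directly. This is the known tin hydride deoxygenation of tertiary alkyl methyl oxalates.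

Step 14. The most likely failure is loss of regiocontrol in the enolisation, with deprotonation at C6 competing with C8, since both are methylene groups and only the branching at C5 tells them apart. The fallback changes the order of events so that enolisation happens while C4 is still fully substituted; then the silyloxy group covers the upper and the methyl group the lower C6 hydrogen. It sets out from 19 and comes back at 25. The enol silyl ether alone would be cleaved (Bu4NF/AcOH, 1 equiv, THF, −78 °C) to the silyloxy ketone F2. Kinetic triflation as in step 14 would give the enol triflate F3, and carbonylation as in step 15 the silyloxy ester F4. Fluoride would free the tertiary alcohol to give hydroxy ester F5, and methyl chlorooxoacetate would convert it into the oxalate F6. Bu3SnH/AIBN would then remove the C4 oxygen with hydrogen delivery anti to C6 and give 25. The radical deoxygenation is used here because a hydrogenation could not be relied on to spare the conjugated ester alkene.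

Step 17. The most likely failure is poor facial selectivity of the hydroboration, so that the trans C7/C8 pair forms on the wrong face relative to C5. Partial hydroboration of the C1=C10 alkene with excess borane is a lesser risk. The fallback replaces kinetic face control by thermodynamic control at C7 and directed delivery at C8. It sets out from 27 and comes back at 29. Hydroboration–oxidation as before would give 29 mixed with the (5R,6R)-configured trans diol F7. Oxidation of the secondary alcohols of the mixture (SO3·pyridine, DMSO, i-Pr2NEt) would give the (5S)-hydroxy ketone F8 from F7 and the (5R)-hydroxy ketone F9 from 29. Mild base (DBU, CH2Cl2) would equilibrate F8 through the enol to F9, in which the side chain is pseudo-equatorial and cis to the ring A branch on C5. Reduction of F9 with Me4NBH(OAc)3 (AcOH/MeCN, −20 °C) delivers hydride from the boron bound to the C11 oxygen to the carbonyl face on the side of the side chain, which gives the trans diol 29. Retro-aldol loss of the side chain is the point to watch in the equilibration, so the base is kept weak and the time short.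

## Further compounds

F0 | step 10 | none | none
F1 | step 12 | methyl (3R,3aR)-3,8-dimethyl-5-oxo-1,2,3,3a,4,5,6,7-octahydroazulen-3-yl oxalate | CC1=C2CC[C@@](C)(OC(=O)C(=O)OC)[C@@H]2CC(=O)CC1
F2 | step 14 | (3R,3aR)-3,8-dimethyl-3-(triethylsilyloxy)-2,3,3a,4,6,7-hexahydroazulen-5(1H)-one | CC1=C2CC[C@@](C)(O[Si](CC)(CC)CC)[C@@H]2CC(=O)CC1
F3 | step 14 | (3R,3aR)-3,8-dimethyl-3-(triethylsilyloxy)-1,2,3,3a,4,7-hexahydroazulen-5-yl trifluoromethanesulfonate | CC1=C2CC[C@@](C)(O[Si](CC)(CC)CC)[C@@H]2CC(OS(=O)(=O)C(F)(F)F)=CC1
F4 | step 14 | methyl (3R,3aR)-3,8-dimethyl-3-(triethylsilyloxy)-1,2,3,3a,4,7-hexahydroazulene-5-carboxylate | CC1=C2CC[C@@](C)(O[Si](CC)(CC)CC)[C@@H]2CC(C(=O)OC)=CC1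
F5 | step 14 | methyl (3R,3aR)-3-hydroxy-3,8-dimethyl-1,2,3,3a,4,7-hexahydroazulene-5-carboxylate | CC1=C2CC[C@@](C)(O)[C@@H]2CC(C(=O)OC)=CC1
F6 | step 14 | methyl (3R,3aR)-5-(methoxycarbonyl)-3,8-dimethyl-1,2,3,3a,4,7-hexahydroazulen-3-yl oxalate | CC1=C2CC[C@@](C)(OC(=O)C(=O)OC)[C@@H]2CC(C(=O)OC)=CC1
F7 | step 17 | (3S,3aS,5R,6R)-5-(2-hydroxypropan-2-yl)-3,8-dimethyl-1,2,3,3a,4,5,6,7-octahydroazulen-6-ol | CC1=C2CC[C@H](C)[C@@H]2C[C@@H](C(C)(C)O)[C@H](O)C1
F8 | step 17 | (3S,3aS,5S)-5-(2-hydroxypropan-2-yl)-3,8-dimethyl-2,3,3a,4,5,7-hexahydroazulen-6(1H)-one | CC1=C2CC[C@H](C)[C@@H]2C[C@@H](C(C)(C)O)C(=O)C1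
F9 | step 17 | (3S,3aS,5R)-5-(2-hydroxypropan-2-yl)-3,8-dimethyl-2,3,3a,4,5,7-hexahydroazulen-6(1H)-one | CC1=C2CC[C@H](C)[C@@H]2C[C@H](C(C)(C)O)C(=O)C1
A1 | alternative 1 | acetonide of diol 29 (C8 and C11 oxygens bridged by an isopropylidene group) | CC1=C2CC[C@H](C)[C@@H]2C[C@H]2[C@@H](OC(C)(C)OC2(C)C)C1
A2 | alternative 1 | eight-membered cyclic sulfone with sulfur between C1 and C10, acetonide on the C8 and C11 oxygens | CC1S(=O)(=O)C2CC[C@H](C)[C@@H]2C[C@H]2[C@@H](OC(C)(C)OC2(C)C)C1
A3 | alternative 2 | 6-benzyloxy-3,8-dimethyl-3-(triethylsilyloxy)-2,3,3a,4,6,7-hexahydroazulen-5(1H)-one (guaiane numbering: 8-benzyloxy-4-silyloxy-1(10)-en-7-one) | CC1=C2CC[C@@](C)(O[Si](CC)(CC)CC)[C@@H]2CC(=O)[C@@H](OCc3ccccc3)C1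
A4 | alternative 2 | triethyl{[1-methyl-3-(prop-1-en-2-yl)cyclopent-2-en-1-yl]oxy}silane | C=C(C)C1=C[C@](C)(O[Si](CC)(CC)CC)CC1
A5 | alternative 2 | 1,1-bis(benzyloxy)-2-(trimethylsilyloxy)prop-2-ene | C=C(O[Si](C)(C)C)C(OCc1ccccc1)OCc1ccccc1
A6 | alternative 3 | tricyclic trienone: dihydroazulen-3-one with the C8 enol oxygen and C11 oxygen in an acetonide | CC1=C2CCC(=O)[C@@H]2C=C3C(=C1)OC(C)(C)OC3(C)C
A7 | alternative 3 | 1-diazo-4-(2,2,4,4,7-pentamethyl-4H-1,3-benzodioxin-6-yl)butan-2-one | [N-]=[N+]=CC(=O)CCc1cc2c(cc1C)OC(C)(C)OC2(C)C
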